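**Assumption.** The target SMILES has no stereocentre and no stereogenic double bond, so polonidine A is achiral and "single enantiomer" is read as "the one achiral compound". Stereocentres in intermediates are transient and are carried as mixtures. 2-Methylbut-3-en-2-amine is taken as purchasable and is used as the free base (liberated from the commercial hydrochloride, which is handling and not a step).

## Analysis of the target

Polonidine A (C27H30N2) consists of two indoles joined C3–CH2–C3′, and each ring nitrogen (N1, N1′) carries a 2-methylbut-3-en-2-yl ("reverse prenyl") group. The molecule has no stereocentre and its two halves are identical, so every operation has to succeed twice. The defining feature is the pair of N1–C(CH3)2(CH=CH2) bonds: each indole nitrogen sits on a fully substituted sp3 carbon. That bond cannot be made by SN2 chemistry, and a tertiary allyl cation or π-allyl species is normally attacked at its primary terminus, while the indole answers at carbon. Seen from the substituent, N1 is simply the nitrogen of an α-tertiary primary amine that has been built into a pyrrole ring (N1–C2–C3–C3a–C7a). The second feature is the unbranched five-carbon chain C2–C3–CH2–C3′–C2′, which maps onto a 2,4-diarylpentanedial. Sensitive groups are the electron-rich indoles with free C2 positions, the diindolylmethane CH2 (acid-labile C3–CH2 bonds, oxidisable), the tertiary allylic N–C bonds (ionisation or prenyl shift under acid) and the two terminal vinyl groups (hydrogenation, Heck chemistry).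

## Retrosynthetic reasoning

**Target 11 to dialdehyde 7 and amine 8.** Both pyrrole rings are opened at N1–C7a and N1–C2, four C–N bonds in all. The cut is made here and not at N1–C(quaternary) because the quaternary N–C bond then never has to be formed: it arrives ready-made in amine 8. What remains is ordinary C–N chemistry at sp2 carbon. Forward, each aldehyde of 7 condenses with 8 (N1–C2, via bis(aldimine) 9), and each enamine nitrogen is then arylated intramolecularly by the ortho C–Br carbon under palladium(0) catalysis (N1–C7a, via 10). One operation closes both heterocycles and installs both reverse-prenyl groups; the precursor 7 is an acyclic dialdehyde without any heterocycle.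

**Dialdehyde 7 to dinitrile 5.** The two aldehyde carbons (future C2, C2′) are taken back to nitriles. The nitrile level is chosen because the carbon chain is easiest to assemble there and because a partial hydride reduction via the metallated aldimine 6 delivers the aldehyde directly.

**Dinitrile 5 to nitrile 1 and formaldehyde 2.** The two C3–CH2 bonds are cut. Formaldehyde 2 supplies the bridging methylene and two molecules of 1 supply C2/C3 and the benzo rings. Forward, base-mediated hydroxymethylation of 1 gives 3, dehydration gives the acrylonitrile 4, and Michael addition of a second anion of 1 gives 5. The stereocentres formed here later become C3 and C3′ (sp2), so no control is needed.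

## Alternatives that were turned down

**Alternative 1:** The textbook disconnection cuts the two N1–C(quaternary) bonds, or equivalently the two C3–CH2 bonds.
- Forward, bis(1H-indol-3-yl)methane A1 would be N-tert-prenylated twice through an oxidative π-prenyl-palladium(II) manifold; or 1-(2-methylbut-3-en-2-yl)-1H-indole A2 would be condensed with formaldehyde 2 under acid.
- The first variant needs stoichiometric copper(II)/silver(I) oxidants to work twice on a substrate with two free C2 positions and an oxidisable, doubly heteroaryl-activated CH2.
- The second variant only moves the same N–C problem to an earlier stage, since A2 must itself be made by that chemistry or by an indoline propargylation, semi-hydrogenation and re-oxidation detour. It also ends with an acid-mediated Friedel–Crafts step on a compound whose tertiary allylic N–C bond can ionise.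
- It is also the route drawn first, which the brief excludes.

**Alternative 2:** The same N–C bonds would be formed by a skeletal rearrangement.
- Forward, A1 would be prenylated dearomatively at C3 and C3′ to give bis[3-(3-methylbut-2-en-1-yl)-3H-indol-3-yl]methane A3. A double thermal 1-aza-Cope shift would then move each prenyl group from C3 to N1 with allylic transposition.
- A bond-energy estimate puts the shift near thermoneutral. The gain from restoring the 1H-indole is largely offset by trading a C–C for a C–N σ-bond, a trisubstituted for a monosubstituted alkene, and by congestion at N1. The ordinary 3-aza-Cope runs in the opposite direction.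
- Neutral aza-Cope barriers call for temperatures well above 200 °C. There, 1,2-shifts of the C3 substituents to C2 (irreversible, giving 2,3-disubstituted indoles) and homolysis of the weak C3–allyl bond would compete.
- The mono-prenylated intermediate on the way to A3 also holds a C3–CH2 bond set up for retro-Mannich fragmentation.
- The route is short, but neither of its two steps can be defended.

**Alternative 3:** A double Fischer indolisation cuts N1–C2 and C3–C3a of both rings.
- Forward, pentanedial A5 would be condensed with two molecules of 1-(2-methylbut-3-en-2-yl)-1-phenylhydrazine A4. The five carbons of A5 become C2–C3–CH2–C3′–C2′.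
- The key step is attractive, but A4 is not purchasable. Its N–N bond must be installed on a hindered N-tert-alkylaniline (N-arylation of 8, nitrosation, reduction), which makes a four-step route in which the precursor costs more than the key step wins.
- The indolisation also needs acid and heat while an aniline-type nitrogen carries a tertiary allylic group. That invites ionisation or a charge-accelerated shift of the prenyl group to the ring.
- The risk would sit in two places (N–N formation and the acid step).

Key step: step 3

## Route

**Step 1**
Reactants: 1 2-(2-bromophenyl)acetonitrile (2.2 equiv); 2 formaldehyde (1 equiv, as paraformaldehyde)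
Product: 5 2,4-bis(2-bromophenyl)pentanedinitrile (meso/rac mixture), via hydroxymethyl nitrile 3 (not isolated), via arylacrylonitrile 4 (not isolated)
Conditions: (CH2O)n, NaOEt (0.2 equiv), EtOH, 0 °C → rt
Reagents that add atoms: none
Why: Knoevenagel-type hydroxymethylation and dehydration to 4, then Michael addition of a second nitrile anion; the excess of 1 over 2 should ensure that 4 is taken up by the anion of 1 and not by the anion of 5. Two stereocentres form without control and are erased in step 3.

**Step 2**
Reactants: 5 2,4-bis(2-bromophenyl)pentanedinitrile
Product: 7 2,4-bis(2-bromophenyl)pentanedial (meso/rac mixture), via bis(aluminium aldimine) 6 (not isolated)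
Conditions: DIBAL-H (2.4 equiv), PhMe, −78 °C; then 1 M aq. HCl, 0 °C; used crude
Reagents that add atoms: water, O
Why: Partial hydride reduction of a nitrile stops at the N-aluminio aldimine at −78 °C, and acidic work-up hydrolyses it to the aldehyde; aryl bromides are inert to DIBAL-H at this temperature. The 1,5-dialdehyde cannot undergo intramolecular aldol closure (only a four-membered ring is available) and is taken on without purification.

**Step 3**
Reactants: 7 2,4-bis(2-bromophenyl)pentanedial; 8 2-methylbut-3-en-2-amine
Product: 11 polonidine A, bis[1-(2-methylbut-3-en-2-yl)-1H-indol-3-yl]methane, via bis(aldimine) 9 (not isolated), via indole aldimine 10 (not isolated)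
Conditions: 8 (6 equiv), 4 Å MS, PhMe, 0 °C → rt; evaporate excess 8; then Pd2(dba)3 (2.5 mol %), XPhos (10 mol %), NaOtBu (3 equiv), PhMe, 100 °C
Reagents that add atoms: none
Why: Each aldehyde of 7 condenses with the α-tertiary amine 8 to give bis(aldimine) 9, which equilibrates with its aryl-conjugated N–H enamine tautomers and is deprotonated by NaOtBu to 1-azaallyl anions. Pd(0) inserts into the ortho C–Br bond, the azaallyl nitrogen binds to palladium, and C–N reductive elimination closes the pyrrole ring, once to give 10 and a second time to give 11. The closest known reaction type is the intramolecular Buchwald–Hartwig N-arylation of 2-(2-haloaryl) imines/enamines that ends the imine/o-dihaloarene and enol triflate/aryl halide indole annulations. Each ring closes by N1–C7a bond formation, a five-membered closure by reductive elimination from a six-membered azapalladacycle, and aromatisation to the indole makes it irreversible. No stereocentre is formed: the two stereocentres of 7 become the sp2 carbons C3 and C3′, so both diastereomers converge on achiral 11. Two selectivities are needed: bis(imine) formation instead of 1:1 cyclocondensation of the 1,5-dialdehyde with one amine to a 1,4-dihydropyridine, and N- instead of C-arylation of the ambident azaallyl unit. The first is secured by the excess of 8, by its α-quaternary carbon (which disfavours a ring nitrogen flanked by two ring carbons) and by condensing cold before base or heat is applied; the second because the azaallyl carbon is already fully substituted, so C-arylation would have to build a quaternary centre. The vinyl groups should be spared because a Heck closure from the aryl–palladium species would need a ring of eight or more atoms, and the N–C(quaternary) bonds arrive intact in 8.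

## Compound list

1 | 2-(2-bromophenyl)acetonitrile | N#CCc1ccccc1Br | starting material
2 | formaldehyde (used as paraformaldehyde) | C=O | starting material
3 | 2-(2-bromophenyl)-3-hydroxypropanenitrile (not isolated) | N#CC(CO)c1ccccc1Br | intermediate
4 | 2-(2-bromophenyl)prop-2-enenitrile (not isolated) | C=C(C#N)c1ccccc1Br | intermediate
5 | 2,4-bis(2-bromophenyl)pentanedinitrile (meso/rac mixture) | N#CC(CC(C#N)c1ccccc1Br)c1ccccc1Br | intermediate
6 | N,N′-bis(diisobutylaluminio)-2,4-bis(2-bromophenyl)pentane-1,5-diimine (not isolated) | CC(C)C[Al](CC(C)C)N=CC(CC(C=N[Al](CC(C)C)CC(C)C)c1ccccc1Br)c1ccccc1Br | intermediate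
7 | 2,4-bis(2-bromophenyl)pentanedial (meso/rac mixture) | O=CC(CC(C=O)c1ccccc1Br)c1ccccc1Br | intermediate
8 | 2-methylbut-3-en-2-amine | C=CC(C)(C)N | starting material
9 | 2,4-bis(2-bromophenyl)-N,N′-bis(2-methylbut-3-en-2-yl)pentane-1,5-diimine (not isolated; in equilibrium with its enamine tautomers) | C=CC(C)(C)N=CC(CC(C=NC(C)(C)C=C)c1ccccc1Br)c1ccccc1Br | intermediate
10 | 2-(2-bromophenyl)-N-(2-methylbut-3-en-2-yl)-3-[1-(2-methylbut-3-en-2-yl)-1H-indol-3-yl]propan-1-imine (not isolated) | C=CC(C)(C)N=CC(Cc1cn(C(C)(C)C=C)c2ccccc12)c1ccccc1Br | intermediate
11 | polonidine A, bis[1-(2-methylbut-3-en-2-yl)-1H-indol-3-yl]methane | C=CC(C)(C)n1cc(Cc2cn(C(C)(C)C=C)c3ccccc23)c2ccccc21 | target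

## Step count and least certain steps

Total step count: 3. Longest linear sequence: 3 steps (1 → 5 → 7 → 11).

**Step 3 (key step).**
- The most likely failure is diversion during the condensation: one molecule of amine may condense with both aldehyde groups and close a six-membered ring, which would lock the nitrogen in a form that can no longer be arylated.
- Less likely failures are cross-arylation at the azaallyl carbon of the other half and slow reductive elimination at the hindered nitrogen.
- The fallback reverses the order of the two C–N bond formations, so that each nitrogen is committed to its own arene before it meets a carbonyl group. It sets out from 7 and returns at 11.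
  - Dialdehyde 7 is masked with trimethyl orthoformate and catalytic acid in methanol as the bis(dimethyl acetal) 1,1,5,5-tetramethoxy-2,4-bis(2-bromophenyl)pentane F1.
  - F1 undergoes a double intermolecular Buchwald–Hartwig amination with 8 (palladium(0), bulky biarylphosphine, NaOtBu) to give 2,2′-(1,1,5,5-tetramethoxypentane-2,4-diyl)bis[N-(2-methylbut-3-en-2-yl)aniline] F2.
  - Mild aqueous acid (pyridinium tosylate, wet acetone) should then unmask the aldehydes of F2, which cyclise onto the neighbouring anilines and dehydrate to 11.
  - Closure onto the proximal aldehyde is five-membered; onto the distal one it would be seven-membered.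

**Step 2.**
- The α-C–H of 5 is benzylic and α to the nitrile, so deprotonation may compete with hydride delivery; partial over-reduction to the amine is also possible. Either would give mixtures at two sites at once.
- The fallback is an oxidation-state detour that sets out from 5 and returns at 7.
  - Pinner methanolysis (HCl, MeOH, then water) gives dimethyl 2,4-bis(2-bromophenyl)pentanedioate F3.
  - LiBH4 reduces F3 to 2,4-bis(2-bromophenyl)pentane-1,5-diol F4.
  - Swern oxidation of F4 activates both hydroxyl groups before base is added, so it should give 7 without lactol or lactone formation.

**Step 1.**
- The anion of product 5 may add to further acrylonitrile 4, and 4 may polymerise, giving oligomers instead of the 2:1 adduct.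
- The fallback releases 4 slowly from a stable Mannich base. It sets out from 1 and returns at 5.
  - Lithiated 1 (LiHMDS, THF, −78 °C) is aminomethylated with N,N-dimethylmethyleneiminium iodide to 2-(2-bromophenyl)-3-(dimethylamino)propanenitrile F5.
  - Iodomethane converts F5 into [2-(2-bromophenyl)-2-cyanoethyl]trimethylammonium iodide F6.
  - F6 is added slowly to the sodium anion of 1 (NaH, 2.2 equiv, THF, 0 °C). Elimination generates 4 at low stationary concentration in the presence of excess nucleophile, and Michael addition gives 5.

## Further compounds

F1 | step 3 | 1,1,5,5-tetramethoxy-2,4-bis(2-bromophenyl)pentane | COC(OC)C(CC(C(OC)OC)c1ccccc1Br)c1ccccc1Br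
F2 | step 3 | 2,2′-(1,1,5,5-tetramethoxypentane-2,4-diyl)bis[N-(2-methylbut-3-en-2-yl)aniline] | COC(OC)C(CC(C(OC)OC)c1ccccc1NC(C)(C)C=C)c1ccccc1NC(C)(C)C=C
F3 | step 2 | dimethyl 2,4-bis(2-bromophenyl)pentanedioate | COC(=O)C(CC(C(=O)OC)c1ccccc1Br)c1ccccc1Br
F4 | step 2 | 2,4-bis(2-bromophenyl)pentane-1,5-diol | OCC(CC(CO)c1ccccc1Br)c1ccccc1Br
F5 | step 1 | 2-(2-bromophenyl)-3-(dimethylamino)propanenitrile | CN(C)CC(C#N)c1ccccc1Br
F6 | step 1 | [2-(2-bromophenyl)-2-cyanoethyl]trimethylammonium iodide | C[N+](C)(C)CC(C#N)c1ccccc1Br.[I-]
A1 | alternative 1 | bis(1H-indol-3-yl)methane | C(c1c[nH]c2ccccc12)c1c[nH]c2ccccc12
A2 | alternative 1 | 1-(2-methylbut-3-en-2-yl)-1H-indole | C=CC(C)(C)n1ccc2ccccc21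
A3 | alternative 2 | bis[3-(3-methylbut-2-en-1-yl)-3H-indol-3-yl]methane (meso/rac mixture) | CC(C)=CCC1(CC2(CC=C(C)C)C=Nc3ccccc32)C=Nc2ccccc21
A4 | alternative 3 | 1-(2-methylbut-3-en-2-yl)-1-phenylhydrazine | C=CC(C)(C)N(N)c1ccccc1
A5 | alternative 3 | pentanedial | O=CCCCC=O
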